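**Retrosynthetic overview**

1. Target ⇐ hydrodebromination ⇐ Michael addition of a bromo-blocked ring A dienol ester to a ring B aza-quinone methide (an α-methylene ketone released from a methoxymethyl enaminone). This C–CH2 bond joins the rings and creates the quaternary carbon.
2. Ring A nucleophile ⇐ carbinol O-acylation with (2R)-2-methylbutanoyl chloride, C-bromination, and Dieckmann-type closure of a Seebach dioxolanone acylated with (2E)-3-methoxypent-2-enoyl chloride.
3. Ring B electrophile ⇐ ammonolysis of a vinylogous methyl ester ⇐ O-methylation ⇐ C-acylation with (2R)-2-methylbutanoic acid ⇐ the same dioxolanone/Dieckmann sequence with (2E)-3,5-dimethoxypent-2-enoyl chloride.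
4. Both tertiary carbinol centres come from (S)-lactic acid (self-regeneration of stereocentres); both acyl stereocentres come from an Evans methylation.
5. Ring order: ring A and ring B are each closed separately (six-membered carbocycles by intramolecular Claisen condensation), then coupled.

Assumption: ring A is the ester-bearing cyclohexenedione and ring B the aminodienone; enolisable intermediates are written as one tautomer, and a CIP descriptor may change with the drawn tautomer or with bromine substitution without any change in spatial arrangement.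

**Route**

Step 1
Reactants: 1 (4R)-4-benzyl-1,3-oxazolidin-2-one; 2 butanoyl chloride
Product: 3 (4R)-4-benzyl-3-butanoyl-1,3-oxazolidin-2-one
Conditions: n-BuLi (1.05 equiv), THF, -78 °C; then 2, -78 → 0 °C
Reagents that add atoms: none
Why: N-acylation of the lithiated Evans auxiliary with an acid chloride is clean and touches no stereocentre.

Step 2
Reactants: 3 (4R)-4-benzyl-3-butanoyl-1,3-oxazolidin-2-one
Product: 5 (4R)-4-benzyl-3-[(2R)-2-methylbutanoyl]-1,3-oxazolidin-2-one, via sodium Z-enolate 4 (not isolated)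
Conditions: NaN(SiMe3)2 (1.1 equiv), THF, -78 °C; MeI (5 equiv), -78 → -40 °C; chromatography
Reagents that add atoms: iodomethane, CI
Why: Evans asymmetric alkylation, in which the chelated Z-enolate is methylated on the face opposite the benzyl group, sets the (R) α-carbon (minor diastereomer removed by chromatography).

Step 3
Reactants: 5 (4R)-4-benzyl-3-[(2R)-2-methylbutanoyl]-1,3-oxazolidin-2-one
Product: 6 (2R)-2-methylbutanoic acid
Conditions: LiOH·H2O (2 equiv), H2O2 (30 %, 4 equiv), THF/H2O 3:1, 0 °C; Na2SO3; HCl to pH 2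
Reagents that add atoms: hydrogen peroxide, OO
Why: hydroperoxide-mediated exocyclic imide cleavage (auxiliary removal) is non-epimerising and returns auxiliary 1.

Step 4
Reactants: 6 (2R)-2-methylbutanoic acid
Product: 7 (2R)-2-methylbutanoyl chloride
Conditions: (COCl)2 (1.2 equiv), DMF (cat.), CH2Cl2, 0 °C → rt; used as a solution
Reagents that add atoms: oxalyl chloride, ClC(=O)C(Cl)=O
Why: base-free acid chloride formation through the Vilsmeier intermediate avoids ketene formation, so the α-stereocentre is kept.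

Step 5
Reactants: 8 (S)-lactic acid; 9 pivalaldehyde
Product: 10 (2S,5S)-2-tert-butyl-5-methyl-1,3-dioxolan-4-one
Conditions: p-TsOH·H2O (cat.), H2SO4 (cat.), pentane, reflux, Dean–Stark; recrystallise twice (Et2O/pentane, -78 °C)
Reagents that add atoms: none
Why: acid-catalysed acetalisation gives mainly the cis dioxolanone (Seebach), which crystallises diastereomerically pure, so the acetal carbon stores the lactate configuration.

Step 6
Reactants: 11 methyl 3-oxopentanoate
Product: 12 methyl (2E)-3-methoxypent-2-enoate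
Conditions: HC(OMe)3 (1.5 equiv), H2SO4 (cat.), MeOH, rt; distil
Reagents that add atoms: trimethyl orthoformate, COC(OC)OC
Why: acid-catalysed ketalisation and loss of methanol give the thermodynamically favoured (E) enol ether, fixing the methoxy group on the carbon that becomes the ring C–OMe.

Step 7
Reactants: 12 methyl (2E)-3-methoxypent-2-enoate
Product: 13 (2E)-3-methoxypent-2-enoic acid
Conditions: LiOH·H2O (1.5 equiv), THF/MeOH/H2O, 40 °C; HCl to pH 3 at 0 °C
Reagents that add atoms: lithium hydroxide, [Li+].[OH-]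
Why: ester saponification leaves the base-stable vinylogous carbonate intact, and cold acidification avoids enol ether hydrolysis.

Step 8
Reactants: 13 (2E)-3-methoxypent-2-enoic acid
Product: 14 (2E)-3-methoxypent-2-enoyl chloride
Conditions: (COCl)2 (1.2 equiv), DMF (cat.), CH2Cl2, 0 °C → rt; used crude
Reagents that add atoms: oxalyl chloride, ClC(=O)C(Cl)=O
Why: standard acid chloride formation, well known for β-alkoxyacrylic acids.

Step 9
Reactants: 10 (2S,5S)-2-tert-butyl-5-methyl-1,3-dioxolan-4-one; 14 (2E)-3-methoxypent-2-enoyl chloride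
Product: 16 (2S,5R)-2-tert-butyl-5-[(2E)-3-methoxypent-2-enoyl]-5-methyl-1,3-dioxolan-4-one, via lithium dioxolanone enolate 15 (not isolated)
Conditions: LiN(iPr)2 (1.05 equiv), THF, -78 °C; cannulate into 14 (1.2 equiv), THF, -78 °C; AcOH quench
Reagents that add atoms: none
Why: Seebach self-regeneration of stereocentres, in which the planar enolate is C-acylated (crossed Claisen-type acylation) anti to the tert-butyl group, puts the acyl group where the hydrogen was and fixes the quaternary carbinol carbon.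

Step 10
Reactants: 16 (2S,5R)-2-tert-butyl-5-[(2E)-3-methoxypent-2-enoyl]-5-methyl-1,3-dioxolan-4-one
Product: 18 (6S)-5,6-dihydroxy-3-methoxy-4,6-dimethylcyclohexa-2,4-dien-1-one, via lithium dienolate 17 (not isolated)
Conditions: LiN(SiMe3)2 (2.2 equiv), THF, -78 → -20 °C; 1 M HCl, 0 °C
Reagents that add atoms: none
Why: Dieckmann-type intramolecular Claisen condensation, in which the γ-carbon of the dienolate attacks the activated lactone carbonyl and the hemiacetal alkoxide expels pivalaldehyde, closes ring A while the non-enolisable carbinol carbon keeps its configuration.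

Step 11
Reactants: 18 (6S)-5,6-dihydroxy-3-methoxy-4,6-dimethylcyclohexa-2,4-dien-1-one
Product: 19 (6S)-2-bromo-5,6-dihydroxy-3-methoxy-4,6-dimethylcyclohexa-2,4-dien-1-one
Conditions: NBS (1.0 equiv), CH2Cl2, 0 °C, dark
Reagents that add atoms: N-bromosuccinimide, O=C1CCC(=O)N1Br
Why: electrophilic bromination of the vinylogous acid ends at the unsubstituted enol carbon (a 4-bromo-4-methyl isomer is a positive-bromine donor that equilibrates to it), which blocks this carbon for the coupling.

Step 12
Reactants: 19 (6S)-2-bromo-5,6-dihydroxy-3-methoxy-4,6-dimethylcyclohexa-2,4-dien-1-one; 7 (2R)-2-methylbutanoyl chloride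
Product: 21 (1S)-3-bromo-6-hydroxy-4-methoxy-1,5-dimethyl-2-oxocyclohexa-3,5-dien-1-yl (2R)-2-methylbutanoate, via dilithium alkoxide-dienolate 20 (not isolated)
Conditions: LiN(SiMe3)2 (2.1 equiv), THF, -78 °C; 7 (1.1 equiv), -78 → -30 °C; 1 M HCl
Reagents that add atoms: none
Why: esterification by O-acylation of the dianion occurs at the localised tertiary alkoxide, not at the delocalised bromo-dienolate, and the absence of an amine base avoids ketene formation and loss of the acyl stereocentre.

Step 13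
Reactants: 22 methyl 5-methoxy-3-oxopentanoate
Product: 23 methyl (2E)-3,5-dimethoxypent-2-enoate
Conditions: HC(OMe)3 (1.5 equiv), H2SO4 (cat.), MeOH, rt
Reagents that add atoms: trimethyl orthoformate, COC(OC)OC
Why: the same acid-catalysed enol ether formation as in step 6 gives the (E) β-methoxy enoate with the future bridge carbon already carrying a methoxy leaving group.

Step 14
Reactants: 23 methyl (2E)-3,5-dimethoxypent-2-enoate
Product: 24 (2E)-3,5-dimethoxypent-2-enoic acid
Conditions: LiOH·H2O (1.5 equiv), THF/MeOH/H2O, rt; HCl to pH 3 at 0 °C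
Reagents that add atoms: lithium hydroxide, [Li+].[OH-]
Why: ester saponification under mild conditions that do not eliminate the β-methoxy group.

Step 15
Reactants: 24 (2E)-3,5-dimethoxypent-2-enoic acid
Product: 25 (2E)-3,5-dimethoxypent-2-enoyl chloride
Conditions: (COCl)2 (1.2 equiv), DMF (cat.), CH2Cl2, 0 °C → rt; used crude
Reagents that add atoms: oxalyl chloride, ClC(=O)C(Cl)=O
Why: standard acid chloride formation as in step 8.

Step 16
Reactants: 10 (2S,5S)-2-tert-butyl-5-methyl-1,3-dioxolan-4-one; 25 (2E)-3,5-dimethoxypent-2-enoyl chloride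
Product: 27 (2S,5R)-2-tert-butyl-5-[(2E)-3,5-dimethoxypent-2-enoyl]-5-methyl-1,3-dioxolan-4-one, via sodium dioxolanone enolate 26 (not isolated)
Conditions: NaN(SiMe3)2 (1.05 equiv), THF, -78 °C, 20 min; cannulate into 25 (1.2 equiv), THF, -78 °C; AcOH quench
Reagents that add atoms: none
Why: Seebach enolate C-acylation anti to the tert-butyl group sets the ring B carbinol carbon with retention; the silazide base is used here because its by-product HN(SiMe3)2, unlike a secondary amine, neither consumes 25 nor promotes E1cB loss of its β-methoxy group.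

Step 17
Reactants: 27 (2S,5R)-2-tert-butyl-5-[(2E)-3,5-dimethoxypent-2-enoyl]-5-methyl-1,3-dioxolan-4-one
Product: 29 (6S)-5,6-dihydroxy-3-methoxy-4-(methoxymethyl)-6-methylcyclohexa-2,4-dien-1-one, via lithium dienolate 28 (not isolated)
Conditions: LiN(SiMe3)2 (2.2 equiv), THF, -78 → -40 °C; 1 M HCl, 0 °C
Reagents that add atoms: none
Why: Dieckmann-type intramolecular Claisen condensation as in step 10 closes ring B, the low temperature suppresses β-elimination of methoxide, and the two different ring arms keep the carbinol centre configurationally fixed.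

Step 18
Reactants: 29 (6S)-5,6-dihydroxy-3-methoxy-4-(methoxymethyl)-6-methylcyclohexa-2,4-dien-1-one; 6 (2R)-2-methylbutanoic acid
Product: 31 (6R)-5,6-dihydroxy-3-methoxy-2-(methoxymethyl)-6-methyl-4-[(2R)-2-methylbutanoyl]cyclohexa-2,4-dien-1-one, via enol ester 30 (not isolated)
Conditions: DCC (1.15 equiv), DMAP (0.3 equiv), CH2Cl2, 0 °C → rt, 18 h
Reagents that add atoms: none
Why: Steglich O-acylation of the enol followed by DMAP-catalysed O-to-C acyl migration (Fries-type, the standard triketone synthesis) places the acyl group on the only free enolic CH, with the chelated triketone as the thermodynamic sink.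

Step 19
Reactants: 31 (6R)-5,6-dihydroxy-3-methoxy-2-(methoxymethyl)-6-methyl-4-[(2R)-2-methylbutanoyl]cyclohexa-2,4-dien-1-one
Product: 32 (6R)-6-hydroxy-3,5-dimethoxy-2-(methoxymethyl)-6-methyl-4-[(2R)-2-methylbutanoyl]cyclohexa-2,4-dien-1-one
Conditions: Me3SiCHN2 (1.5 equiv), MeOH/toluene 1:4, 0 °C
Reagents that add atoms: (trimethylsilyl)diazomethane, C[Si](C)(C)C=[N+]=[N-]
Why: diazomethane O-methylation of the chelated ring enol, as with 2-acylcyclohexane-1,3-diones, turns the C5 hydroxyl into a vinylogous methyl ester.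

Step 20
Reactants: 32 (6R)-6-hydroxy-3,5-dimethoxy-2-(methoxymethyl)-6-methyl-4-[(2R)-2-methylbutanoyl]cyclohexa-2,4-dien-1-one
Product: 33 (6R)-5-amino-6-hydroxy-3-methoxy-2-(methoxymethyl)-6-methyl-4-[(2R)-2-methylbutanoyl]cyclohexa-2,4-dien-1-one
Conditions: NH3 (7 M in MeOH, 5 equiv), 0 °C → rt
Reagents that add atoms: ammonia, N
Why: addition–elimination of ammonia at the C5 methoxy carbon, which is conjugated to both the acyl carbonyl and the ring ketone and is therefore the more electrophilic vinylogous ester, gives the hydrogen-bonded enaminone.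

Step 21
Reactants: 21 (1S)-3-bromo-6-hydroxy-4-methoxy-1,5-dimethyl-2-oxocyclohexa-3,5-dien-1-yl (2R)-2-methylbutanoate; 33 (6R)-5-amino-6-hydroxy-3-methoxy-2-(methoxymethyl)-6-methyl-4-[(2R)-2-methylbutanoyl]cyclohexa-2,4-dien-1-one
Product: 35 (1S,5R)-5-{[(5R)-4-amino-5-hydroxy-2-methoxy-5-methyl-3-[(2R)-2-methylbutanoyl]-6-oxocyclohexa-1,3-dien-1-yl]methyl}-3-bromo-4-methoxy-1,5-dimethyl-2,6-dioxocyclohex-3-en-1-yl (2R)-2-methylbutanoate, via aza-quinone methide 34 (not isolated)
Conditions: 21 (1.5 equiv), Sc(OTf)3 (10 mol %), 4 Å MS, CH2Cl2/(CF3)2CHOH 4:1, 0 °C → rt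
Reagents that add atoms: none
Why: intermolecular Michael addition, in which Lewis acid-assisted loss of methanol gives an α-methylene ketone and the methyl-bearing enol carbon of 21 adds to it (the other enol carbon is blocked by bromine) anti to the acyloxy group, sets the quaternary centre trans to the ester.

Step 22
Reactants: 35 (1S,5R)-5-{[(5R)-4-amino-5-hydroxy-2-methoxy-5-methyl-3-[(2R)-2-methylbutanoyl]-6-oxocyclohexa-1,3-dien-1-yl]methyl}-3-bromo-4-methoxy-1,5-dimethyl-2,6-dioxocyclohex-3-en-1-yl (2R)-2-methylbutanoate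
Product: 36 (1R,5R)-5-{[(5R)-4-amino-5-hydroxy-2-methoxy-5-methyl-3-[(2R)-2-methylbutanoyl]-6-oxocyclohexa-1,3-dien-1-yl]methyl}-4-methoxy-1,5-dimethyl-2,6-dioxocyclohex-3-en-1-yl (2R)-2-methylbutanoate (gilluone B)
Conditions: Bu3SnH (1.3 equiv), Pd(PPh3)4 (5 mol %), THF, rt
Reagents that add atoms: none
Why: palladium-catalysed hydrodebromination (oxidative addition of zerovalent palladium to the vinyl C–Br bond, hydride transfer from tin, reductive elimination) removes the blocking group without touching any stereocentre.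

**Compound list**

1 | (4R)-4-benzyl-1,3-oxazolidin-2-one | O=C1N[C@H](Cc2ccccc2)CO1 | starting material
2 | butanoyl chloride | CCCC(Cl)=O | starting material
3 | (4R)-4-benzyl-3-butanoyl-1,3-oxazolidin-2-one | CCCC(=O)N1[C@H](Cc2ccccc2)COC1=O | intermediate
4 | sodium Z-enolate of 3 | CC/C=C(\[O-])N1[C@H](Cc2ccccc2)COC1=O.[Na+] | intermediate
5 | (4R)-4-benzyl-3-[(2R)-2-methylbutanoyl]-1,3-oxazolidin-2-one | CC[C@@H](C)C(=O)N1[C@H](Cc2ccccc2)COC1=O | intermediate
6 | (2R)-2-methylbutanoic acid | CC[C@@H](C)C(O)=O | intermediate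
7 | (2R)-2-methylbutanoyl chloride | CC[C@@H](C)C(Cl)=O | intermediate
8 | (S)-lactic acid | C[C@H](O)C(O)=O | starting material
9 | pivalaldehyde | CC(C)(C)C=O | starting material
10 | (2S,5S)-2-tert-butyl-5-methyl-1,3-dioxolan-4-one | C[C@@H]1O[C@H](C(C)(C)C)OC1=O | intermediate
11 | methyl 3-oxopentanoate | CCC(=O)CC(=O)OC | starting material
12 | methyl (2E)-3-methoxypent-2-enoate | CC/C(OC)=C\C(=O)OC | intermediate
13 | (2E)-3-methoxypent-2-enoic acid | CC/C(OC)=C\C(O)=O | intermediate
14 | (2E)-3-methoxypent-2-enoyl chloride | CC/C(OC)=C\C(Cl)=O | intermediate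
15 | lithium (2S)-2-tert-butyl-5-methyl-1,3-dioxol-4-olate | CC1=C([O-])O[C@@H](C(C)(C)C)O1.[Li+] | intermediate
16 | (2S,5R)-2-tert-butyl-5-[(2E)-3-methoxypent-2-enoyl]-5-methyl-1,3-dioxolan-4-one | CC/C(OC)=C\C(=O)[C@@]1(C)O[C@H](C(C)(C)C)OC1=O | intermediate
17 | lithium dienolate of 16 (γ-deprotonated, alkene geometry not fixed) | CC=C(OC)C=C([O-])[C@@]1(C)O[C@H](C(C)(C)C)OC1=O.[Li+] | intermediate
18 | (6S)-5,6-dihydroxy-3-methoxy-4,6-dimethylcyclohexa-2,4-dien-1-one | C[C@@]1(O)C(=O)C=C(OC)C(C)=C1O | intermediate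
19 | (6S)-2-bromo-5,6-dihydroxy-3-methoxy-4,6-dimethylcyclohexa-2,4-dien-1-one | C[C@@]1(O)C(=O)C(Br)=C(OC)C(C)=C1O | intermediate
20 | dilithium alkoxide-dienolate of 19 | C[C@@]1([O-])C(=O)C(Br)=C(OC)C(C)=C1[O-].[Li+].[Li+] | intermediate
21 | (1S)-3-bromo-6-hydroxy-4-methoxy-1,5-dimethyl-2-oxocyclohexa-3,5-dien-1-yl (2R)-2-methylbutanoate | CC[C@@H](C)C(=O)O[C@]1(C)C(=O)C(Br)=C(OC)C(C)=C1O | intermediate
22 | methyl 5-methoxy-3-oxopentanoate | COCCC(=O)CC(=O)OC | starting material
23 | methyl (2E)-3,5-dimethoxypent-2-enoate | COCC/C(OC)=C\C(=O)OC | intermediate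
24 | (2E)-3,5-dimethoxypent-2-enoic acid | COCC/C(OC)=C\C(O)=O | intermediate
25 | (2E)-3,5-dimethoxypent-2-enoyl chloride | COCC/C(OC)=C\C(Cl)=O | intermediate
26 | sodium (2S)-2-tert-butyl-5-methyl-1,3-dioxol-4-olate | CC1=C([O-])O[C@@H](C(C)(C)C)O1.[Na+] | intermediate
27 | (2S,5R)-2-tert-butyl-5-[(2E)-3,5-dimethoxypent-2-enoyl]-5-methyl-1,3-dioxolan-4-one | COCC/C(OC)=C\C(=O)[C@@]1(C)O[C@H](C(C)(C)C)OC1=O | intermediate
28 | lithium dienolate of 27 (γ-deprotonated, alkene geometry not fixed) | COCC=C(OC)C=C([O-])[C@@]1(C)O[C@H](C(C)(C)C)OC1=O.[Li+] | intermediate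
29 | (6S)-5,6-dihydroxy-3-methoxy-4-(methoxymethyl)-6-methylcyclohexa-2,4-dien-1-one | C[C@@]1(O)C(=O)C=C(OC)C(COC)=C1O | intermediate
30 | (6S)-6-hydroxy-3-methoxy-2-(methoxymethyl)-6-methyl-5-oxocyclohexa-1,3-dien-1-yl (2R)-2-methylbutanoate (enol ester) | C[C@@]1(O)C(=O)C=C(OC)C(COC)=C1OC(=O)[C@H](C)CC | intermediate
31 | (6R)-5,6-dihydroxy-3-methoxy-2-(methoxymethyl)-6-methyl-4-[(2R)-2-methylbutanoyl]cyclohexa-2,4-dien-1-one | C[C@@]1(O)C(O)=C(C(=O)[C@H](C)CC)C(OC)=C(COC)C1=O | intermediate
32 | (6R)-6-hydroxy-3,5-dimethoxy-2-(methoxymethyl)-6-methyl-4-[(2R)-2-methylbutanoyl]cyclohexa-2,4-dien-1-one | C[C@@]1(O)C(OC)=C(C(=O)[C@H](C)CC)C(OC)=C(COC)C1=O | intermediate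
33 | (6R)-5-amino-6-hydroxy-3-methoxy-2-(methoxymethyl)-6-methyl-4-[(2R)-2-methylbutanoyl]cyclohexa-2,4-dien-1-one | C[C@@]1(O)C(N)=C(C(=O)[C@H](C)CC)C(OC)=C(COC)C1=O | intermediate
34 | (6R)-6-hydroxy-5-imino-3-methoxy-6-methyl-2-methylidene-4-[(2R)-2-methylbutanoyl]cyclohex-3-en-1-one (aza-quinone methide) | C=C1C(=O)[C@](C)(O)C(=N)C(C(=O)[C@H](C)CC)=C1OC | intermediate
35 | (1S,5R)-5-{[(5R)-4-amino-5-hydroxy-2-methoxy-5-methyl-3-[(2R)-2-methylbutanoyl]-6-oxocyclohexa-1,3-dien-1-yl]methyl}-3-bromo-4-methoxy-1,5-dimethyl-2,6-dioxocyclohex-3-en-1-yl (2R)-2-methylbutanoate | CC[C@@H](C)C(=O)O[C@]1(C)C(=O)C(Br)=C(OC)[C@@](C)(CC2=C(OC)C(C(=O)[C@H](C)CC)=C(N)[C@@](C)(O)C2=O)C1=O | intermediate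
36 | gilluone B, (1R,5R)-5-{[(5R)-4-amino-5-hydroxy-2-methoxy-5-methyl-3-[(2R)-2-methylbutanoyl]-6-oxocyclohexa-1,3-dien-1-yl]methyl}-4-methoxy-1,5-dimethyl-2,6-dioxocyclohex-3-en-1-yl (2R)-2-methylbutanoate | CC[C@@H](C)C(=O)O[C@]1(C)C(=O)C=C(OC)[C@@](C)(CC2=C(OC)C(C(=O)[C@H](C)CC)=C(N)[C@@](C)(O)C2=O)C1=O | target

**Summary**

Total step count: 22.
Longest linear sequence: 10 steps (steps 13 to 22, from 22 to 36).

The three steps most likely to fail:

Step 21 (Michael coupling). The methoxymethyl group may ionise sluggishly, and O-alkylation or attack on the wrong face at the new quaternary carbon may compete. The fallback sets out from 33 and 21 and comes back to the route at 35. Oxidise the methoxymethyl group of 33 with DDQ in wet CH2Cl2 to the ring B aldehyde F1. Add the enol 21 to it with TiCl4 in CH2Cl2 at -78 °C (aldol addition organised by chelation of the aldehyde and the enol oxygen) to give the bromo carbinol F2 as a carbinol mixture. Remove the hydroxyl by ionic deoxygenation with Et3SiH and CF3CO2H, which gives 35.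

Step 20 (ammonolysis, which also depends on the regiochemistry of step 19). Ammonia could displace the C3 methoxy group or attack the acyl carbonyl, and diazomethane could methylate another oxygen. The fallback sets out from 31 and comes back at 33. Treat 31 with (COCl)2 and catalytic DMF to give the vinylogous acid chloride F3. Displace chloride with NaN3 in DMF to give the vinyl azide F4. Reduce by the Staudinger reaction (PPh3 in THF, then H2O) to reach 33 without using ammonia.

Step 22 (debromination). The tin hydride with zerovalent palladium could reduce or insert elsewhere in the presence of the free enaminone. The fallback sets out from 21 and 32 and comes back at 36. Couple 21 with the bis-methoxy dienone 32 (BF3·OEt2, CH2Cl2, -40 °C, the same Michael addition through the methide) to give the bromo bis-methoxy adduct F5. Cleave the C–Br bond by hydrogenolysis (H2, Pd/C, NaOAc, EtOAc) to give the debrominated bis-methoxy adduct F6. Finish with NH3 in MeOH as in step 20, which gives 36.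

**Further compounds**

F1 | step 21 | (5R)-4-amino-5-hydroxy-2-methoxy-5-methyl-3-[(2R)-2-methylbutanoyl]-6-oxocyclohexa-1,3-diene-1-carbaldehyde | C[C@@]1(O)C(N)=C(C(=O)[C@H](C)CC)C(OC)=C(C=O)C1=O
F2 | step 21 | bromo carbinol, 35 with CH(OH) in place of the bridging CH2 (carbinol carbon as a mixture) | CC[C@@H](C)C(=O)O[C@]1(C)C(=O)C(Br)=C(OC)[C@@](C)(C(O)C2=C(OC)C(C(=O)[C@H](C)CC)=C(N)[C@@](C)(O)C2=O)C1=O
F3 | step 20 | (6S)-5-chloro-6-hydroxy-3-methoxy-2-(methoxymethyl)-6-methyl-4-[(2R)-2-methylbutanoyl]cyclohexa-2,4-dien-1-one | C[C@@]1(O)C(Cl)=C(C(=O)[C@H](C)CC)C(OC)=C(COC)C1=O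
F4 | step 20 | (6R)-5-azido-6-hydroxy-3-methoxy-2-(methoxymethyl)-6-methyl-4-[(2R)-2-methylbutanoyl]cyclohexa-2,4-dien-1-one | C[C@@]1(O)C(N=[N+]=[N-])=C(C(=O)[C@H](C)CC)C(OC)=C(COC)C1=O
F5 | step 22 | bromo bis-methoxy adduct, 35 with OMe in place of NH2 | CC[C@@H](C)C(=O)O[C@]1(C)C(=O)C(Br)=C(OC)[C@@](C)(CC2=C(OC)C(C(=O)[C@H](C)CC)=C(OC)[C@@](C)(O)C2=O)C1=O
F6 | step 22 | debrominated bis-methoxy adduct, 36 with OMe in place of NH2 | CC[C@@H](C)C(=O)O[C@]1(C)C(=O)C=C(OC)[C@@](C)(CC2=C(OC)C(C(=O)[C@H](C)CC)=C(OC)[C@@](C)(O)C2=O)C1=O
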